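**Plan**

- Retrosynthesis: the furan ring of the benzofuran is cut at C3'–C3a' and O1'–C2', giving 5-acetyl dihydrobenzofuran 18 and O-aryl hydroxylamine 22. The acetyl–C5 bond is then cut back to an aryl bromide, and the dihydrofuran ring at O1–C2 (phenol onto a benzylic carbinol) and C2–C3 (aldol).
- Enabling feature: C2' of the benzofuran carries C5 of the dihydrobenzofuran and can be the carbonyl carbon of a methyl ketone, and C3' is an unsubstituted CH (the ketone methyl). O1' and C3a' are neighbours on a guaiacyl ring whose other ortho carbon (C7') is blocked by OMe.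
- Forward: 5-bromo-o-vanillin → arylacetyl oxazolidinone → syn-aldol with MOM-vanillin → diol → acid closes the dihydrofuran ring → acetylation and Stille installation of the acetyl group → one-pot oxime ether formation, [3,3] shift and cyclisation closes the benzofuran → deacetylation.
- The ketone is carried as a bromide because a methyl ketone would not survive boron enolisation and LiBH4.
- Stereochemistry: C3 (R) comes from (S)-4-benzyl-2-oxazolidinone in the Evans aldol; C2 (S) is set trans to C3 in the acid-mediated ring closure; both are spectators afterwards.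

Key step: step 13

Remark on the chemistry: unprimed locants refer to the 2,3-dihydrobenzofuran and primed locants to the benzofuran; the SMILES is read as the trans (2S,3R) isomer, and the C2-aryl phenol is carried as an acetate (not a benzyl ether) through the key step.

**Route**

Step 1
Reactants: 1 5-bromo-2-hydroxy-3-methoxybenzaldehyde
Product: 2 5-bromo-3-methoxy-2-(methoxymethoxy)benzaldehyde
Conditions: MOMCl, i-Pr2NEt, CH2Cl2, 0 °C to rt
Reagents that add atoms: chloromethyl methyl ether, COCCl
Why: O-alkylation of the only phenol (MOM acetal protection) should be clean, and the MOM ether tolerates the basic, boron-enolate and hydride steps ahead yet leaves in the acid of step 8.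

Step 2
Reactants: 2 5-bromo-3-methoxy-2-(methoxymethoxy)benzaldehyde
Product: 4 2-[5-bromo-3-methoxy-2-(methoxymethoxy)phenyl]acetonitrile, via N-(1-tosylalkenyl)formamide 3 (not isolated)
Conditions: TosMIC, KOt-Bu, DME, −35 °C; then MeOH, reflux
Reagents that add atoms: tosylmethyl isocyanide, Cc1ccc(cc1)S(=O)(=O)C[N+]#[C-]
Why: van Leusen reductive cyanation, in which the TosMIC anion adds to the aldehyde, the oxazoline opens to vinylformamide 3 and methanolysis with loss of sulfinate should deliver the one-carbon-homologated nitrile, a conversion well established for electron-rich benzaldehydes.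

Step 3
Reactants: 4 2-[5-bromo-3-methoxy-2-(methoxymethoxy)phenyl]acetonitrile
Product: 5 2-[5-bromo-3-methoxy-2-(methoxymethoxy)phenyl]acetic acid
Conditions: KOH, EtOH/H2O, reflux; then cold 1 M HCl to pH 3
Reagents that add atoms: water, O; potassium hydroxide, [K+].[OH-]
Why: alkaline nitrile hydrolysis leaves the MOM acetal, the aryl bromide and the methyl ether untouched, and a brief cold acidification should free the acid without acetal loss.

Step 4
Reactants: 5 2-[5-bromo-3-methoxy-2-(methoxymethoxy)phenyl]acetic acid; 6 (S)-4-benzyl-2-oxazolidinone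
Product: 8 (S)-4-benzyl-3-{2-[5-bromo-3-methoxy-2-(methoxymethoxy)phenyl]acetyl}oxazolidin-2-one, via mixed pivalic anhydride 7 (not isolated)
Conditions: PivCl, Et3N, THF, −20 °C; then LiCl, 6, −20 °C to rt
Reagents that add atoms: none
Why: N-acylation of the oxazolidinone through the mixed pivalic anhydride is the standard way to attach an arylacetic acid to the Evans auxiliary, attack occurring at the less hindered arylacetyl carbonyl.

Step 5
Reactants: 9 vanillin
Product: 10 3-methoxy-4-(methoxymethoxy)benzaldehyde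
Conditions: MOMCl, i-Pr2NEt, CH2Cl2, 0 °C to rt
Reagents that add atoms: chloromethyl methyl ether, COCCl
Why: the same MOM acetal protection as in step 1 masks the phenol for the boron aldol, and both MOM groups can then be removed together in step 8.

Step 6
Reactants: 8 (S)-4-benzyl-3-{2-[5-bromo-3-methoxy-2-(methoxymethoxy)phenyl]acetyl}oxazolidin-2-one; 10 3-methoxy-4-(methoxymethoxy)benzaldehyde
Product: 12 (S)-4-benzyl-3-{(2S,3S)-2-[5-bromo-3-methoxy-2-(methoxymethoxy)phenyl]-3-hydroxy-3-[3-methoxy-4-(methoxymethoxy)phenyl]propanoyl}oxazolidin-2-one, via Z-dibutylboron enolate 11 (not isolated)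
Conditions: Bu2BOTf, i-Pr2NEt, CH2Cl2, −78 to 0 °C; then 10, −78 to 0 °C; pH 7 buffer, MeOH, H2O2, 0 °C
Reagents that add atoms: none
Why: Evans syn-aldol reaction, in which Z-boron enolate 11 adds to the aldehyde through a closed Zimmerman–Traxler chair on the face away from the benzyl group, which should set the α-carbon as S (the later C3, R once the carbonyl is reduced and the priorities change) and the carbinol carbon as S.

Step 7
Reactants: 12 aldol adduct
Product: 13 (1S,2R)-2-[5-bromo-3-methoxy-2-(methoxymethoxy)phenyl]-1-[3-methoxy-4-(methoxymethoxy)phenyl]propane-1,3-diol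
Conditions: LiBH4, MeOH (1 equiv), THF, 0 °C
Reagents that add atoms: none
Why: reductive cleavage of the N-acyloxazolidinone by LiBH4 should give the 1,3-diol and release the auxiliary without touching the aryl bromide or the MOM ethers, and the α-stereocentre is not enolised under these conditions.

Step 8
Reactants: 13 (1S,2R)-diol
Product: 15 4-[(2S,3R)-5-bromo-3-(hydroxymethyl)-7-methoxy-2,3-dihydro-1-benzofuran-2-yl]-2-methoxyphenol, via MOM-free tetrol 14 (not isolated)
Conditions: HCl (0.5 M), MeOH, 40 °C
Reagents that add atoms: none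
Why: acetal exchange with methanol removes both MOM groups and the electron-rich benzylic carbinol of 14 then ionises to a p-quinone methide type cation that the ortho phenol captures in a 5-exo-trig closure anti to the C3 hydroxymethyl group (acid-catalysed SN1 cyclodehydration as used to form phenylcoumarans), so C2 should emerge S and trans to the fixed C3 centre whatever the carbinol configuration, while the primary alcohol cannot ionise and stays out.

Step 9
Reactants: 15 bromo dihydrobenzofuran phenol alcohol
Product: 16 [(2S,3R)-2-(4-acetoxy-3-methoxyphenyl)-5-bromo-7-methoxy-2,3-dihydro-1-benzofuran-3-yl]methyl acetate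
Conditions: Ac2O, pyridine, DMAP (cat), CH2Cl2, rt
Reagents that add atoms: acetic anhydride, CC(=O)OC(C)=O
Why: DMAP-catalysed acylation esterifies the phenol and the primary alcohol, and the aryl acetate makes the C2 aryl ring electron-poorer and so hardens the benzylic C2–O bond for the acidic key step.

Step 10
Reactants: 16 bromo diacetate
Product: 18 [(2S,3R)-2-(4-acetoxy-3-methoxyphenyl)-5-acetyl-7-methoxy-2,3-dihydro-1-benzofuran-3-yl]methyl acetate, via 1-ethoxyvinyl arene 17 (not isolated)
Conditions: Bu3Sn(C(OEt)=CH2), Pd(PPh3)4 (5 mol %), toluene, 100 °C; then 1 M HCl, THF, rt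
Reagents that add atoms: tributyl(1-ethoxyvinyl)stannane, CCCC[Sn](CCCC)(CCCC)C(=C)OCC; water, O
Why: Stille coupling of the unhindered aryl bromide with the acyl-anion equivalent tributyl(1-ethoxyvinyl)stannane followed by mild acid hydrolysis of enol ether 17 should install the methyl ketone, and the acetates survive both stages.

Step 11
Reactants: 19 dihydroconiferyl alcohol
Product: 20 3-(4-hydroxy-3-methoxyphenyl)propyl acetate
Conditions: EtOAc (solvent), TsOH·H2O (cat), reflux
Reagents that add atoms: ethyl acetate, CCOC(C)=O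
Why: acid-catalysed transesterification with ethyl acetate acylates only the aliphatic hydroxyl because the far less nucleophilic phenol does not exchange under these conditions.

Step 12
Reactants: 20 3-(4-hydroxy-3-methoxyphenyl)propyl acetate
Product: 22 3-[4-(aminooxy)-3-methoxyphenyl]propyl acetate, via potassium phenoxide 21 (not isolated)
Conditions: KOt-Bu (1.0 equiv), THF, 0 °C; then MSH (freshly prepared), CH2Cl2, 0 °C
Reagents that add atoms: O-(mesitylsulfonyl)hydroxylamine, Cc1cc(C)c(S(=O)(=O)ON)c(C)c1
Why: electrophilic amination of the phenoxide at oxygen by O-mesitylsulfonylhydroxylamine (substitution at nitrogen with sulfonate as leaving group) is the established direct route from phenols to O-arylhydroxylamines, and one equivalent of base forms only the phenoxide so the acetate is safe.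

Step 13
Reactants: 18 5-acetyl dihydrobenzofuran diacetate; 22 3-[4-(aminooxy)-3-methoxyphenyl]propyl acetate
Product: 24 3-{2-[(2S,3R)-2-(4-acetoxy-3-methoxyphenyl)-3-(acetoxymethyl)-7-methoxy-2,3-dihydro-1-benzofuran-5-yl]-7-methoxy-1-benzofuran-5-yl}propyl acetate, via O-aryl ketoxime ether 23 (not isolated)
Conditions: MsOH (2.5 equiv), 4 Å molecular sieves, THF, rt, then 60 °C
Reagents that add atoms: none
Why: Acid-catalysed condensation of ketone 18 with aryloxyamine 22 gives O-aryl ketoxime ether 23, whose N-protonated ene-hydroxylamine tautomer undergoes a [3,3] sigmatropic shift that breaks the weak N–O bond and joins the former acetyl methyl carbon (C3') to the free ortho carbon (C3a') of the guaiacyl ring; tautomerisation restores the phenol, which adds to the iminium carbon (O1'–C2'), and loss of ammonium aromatises the furan. The closest known reaction type is the acid-promoted one-pot benzofuran synthesis from O-arylhydroxylamines and enolisable ketones, the oxygen counterpart of the Fischer indole synthesis. The single ring formed, the furan ring of the benzofuran, closes in 5-exo-trig mode by attack of the phenolic oxygen on the C=N carbon. No stereocentre is created, and C2 and C3 of the dihydrobenzofuran are spectators. The step needs regioselectivity and chemoselectivity: the methyl ketone can enolise in one direction only and the second ortho carbon of the aryloxy ring carries OMe, so attack there would give a dienone that cannot aromatise, which leaves C3a' as the only productive site. Ionisation of the benzylic C2–O bond by the acid is held back by the electron-poor 4-acetoxy group on the C2 aryl ring, and any opening would reclose trans because C3 is not touched.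

Step 14
Reactants: 24 triacetate
Product: 25 4-[(2S,3R)-3-(hydroxymethyl)-5-[5-(3-hydroxypropyl)-7-methoxy-1-benzofuran-2-yl]-7-methoxy-2,3-dihydro-1-benzofuran-2-yl]-2-methoxyphenol
Conditions: K2CO3 (cat), MeOH, N2, 0 °C to rt; then NH4Cl
Reagents that add atoms: none
Why: Zemplén-type transesterification with catalytic K2CO3 in methanol should remove the aryl acetate and the two alkyl acetates while leaving the benzofuran, the dihydrobenzofuran stereocentres and the methyl ethers intact.

**Compound list**

1 | 5-bromo-2-hydroxy-3-methoxybenzaldehyde | COc1cc(Br)cc(C=O)c1O | starting material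
2 | 5-bromo-3-methoxy-2-(methoxymethoxy)benzaldehyde | COCOc1c(OC)cc(Br)cc1C=O | intermediate
3 | N-{2-[5-bromo-3-methoxy-2-(methoxymethoxy)phenyl]-1-tosylethenyl}formamide | O=CNC(=Cc1cc(Br)cc(OC)c1OCOC)S(=O)(=O)c1ccc(C)cc1 | intermediate
4 | 2-[5-bromo-3-methoxy-2-(methoxymethoxy)phenyl]acetonitrile | COCOc1c(OC)cc(Br)cc1CC#N | intermediate
5 | 2-[5-bromo-3-methoxy-2-(methoxymethoxy)phenyl]acetic acid | COCOc1c(OC)cc(Br)cc1CC(=O)O | intermediate
6 | (S)-4-benzyl-2-oxazolidinone | O=C1N[C@@H](Cc2ccccc2)CO1 | starting material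
7 | 2-[5-bromo-3-methoxy-2-(methoxymethoxy)phenyl]acetic pivalic anhydride | COCOc1c(OC)cc(Br)cc1CC(=O)OC(=O)C(C)(C)C | intermediate
8 | (S)-4-benzyl-3-{2-[5-bromo-3-methoxy-2-(methoxymethoxy)phenyl]acetyl}oxazolidin-2-one | COCOc1c(OC)cc(Br)cc1CC(=O)N1C(=O)OC[C@@H]1Cc1ccccc1 | intermediate
9 | vanillin | COc1cc(C=O)ccc1O | starting material
10 | 3-methoxy-4-(methoxymethoxy)benzaldehyde | COCOc1ccc(C=O)cc1OC | intermediate
11 | Z-dibutylboron enolate of 8 | CCCCB(CCCC)O/C(=C\c1cc(Br)cc(OC)c1OCOC)N1C(=O)OC[C@@H]1Cc1ccccc1 | intermediate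
12 | (S)-4-benzyl-3-{(2S,3S)-2-[5-bromo-3-methoxy-2-(methoxymethoxy)phenyl]-3-hydroxy-3-[3-methoxy-4-(methoxymethoxy)phenyl]propanoyl}oxazolidin-2-one | COCOc1ccc([C@@H](O)[C@@H](C(=O)N2C(=O)OC[C@@H]2Cc2ccccc2)c2cc(Br)cc(OC)c2OCOC)cc1OC | intermediate
13 | (1S,2R)-2-[5-bromo-3-methoxy-2-(methoxymethoxy)phenyl]-1-[3-methoxy-4-(methoxymethoxy)phenyl]propane-1,3-diol | COCOc1ccc([C@@H](O)[C@@H](CO)c2cc(Br)cc(OC)c2OCOC)cc1OC | intermediate
14 | (1S,2R)-2-(5-bromo-2-hydroxy-3-methoxyphenyl)-1-(4-hydroxy-3-methoxyphenyl)propane-1,3-diol | COc1cc([C@@H](O)[C@@H](CO)c2cc(Br)cc(OC)c2O)ccc1O | intermediate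
15 | 4-[(2S,3R)-5-bromo-3-(hydroxymethyl)-7-methoxy-2,3-dihydro-1-benzofuran-2-yl]-2-methoxyphenol | COc1cc([C@H]2Oc3c(OC)cc(Br)cc3[C@@H]2CO)ccc1O | intermediate
16 | [(2S,3R)-2-(4-acetoxy-3-methoxyphenyl)-5-bromo-7-methoxy-2,3-dihydro-1-benzofuran-3-yl]methyl acetate | COc1cc([C@H]2Oc3c(OC)cc(Br)cc3[C@@H]2COC(C)=O)ccc1OC(C)=O | intermediate
17 | [(2S,3R)-2-(4-acetoxy-3-methoxyphenyl)-5-(1-ethoxyvinyl)-7-methoxy-2,3-dihydro-1-benzofuran-3-yl]methyl acetate | COc1cc([C@H]2Oc3c(OC)cc(C(=C)OCC)cc3[C@@H]2COC(C)=O)ccc1OC(C)=O | intermediate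
18 | [(2S,3R)-2-(4-acetoxy-3-methoxyphenyl)-5-acetyl-7-methoxy-2,3-dihydro-1-benzofuran-3-yl]methyl acetate | COc1cc([C@H]2Oc3c(OC)cc(C(C)=O)cc3[C@@H]2COC(C)=O)ccc1OC(C)=O | intermediate
19 | dihydroconiferyl alcohol, 4-(3-hydroxypropyl)-2-methoxyphenol | OCCCc1ccc(O)c(OC)c1 | starting material
20 | 3-(4-hydroxy-3-methoxyphenyl)propyl acetate | CC(=O)OCCCc1ccc(O)c(OC)c1 | intermediate
21 | potassium 4-(3-acetoxypropyl)-2-methoxyphenoxide | CC(=O)OCCCc1ccc([O-])c(OC)c1.[K+] | intermediate
22 | 3-[4-(aminooxy)-3-methoxyphenyl]propyl acetate | CC(=O)OCCCc1ccc(ON)c(OC)c1 | intermediate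
23 | (E)-O-[4-(3-acetoxypropyl)-2-methoxyphenyl] oxime of ketone 18 | COc1cc([C@H]2Oc3c(OC)cc(/C(C)=N/Oc4ccc(CCCOC(C)=O)cc4OC)cc3[C@@H]2COC(C)=O)ccc1OC(C)=O | intermediate
24 | 3-{2-[(2S,3R)-2-(4-acetoxy-3-methoxyphenyl)-3-(acetoxymethyl)-7-methoxy-2,3-dihydro-1-benzofuran-5-yl]-7-methoxy-1-benzofuran-5-yl}propyl acetate | COc1cc([C@H]2Oc3c(OC)cc(-c4cc5cc(CCCOC(C)=O)cc(OC)c5o4)cc3[C@@H]2COC(C)=O)ccc1OC(C)=O | intermediate
25 | 4-[(2S,3R)-3-(hydroxymethyl)-5-[5-(3-hydroxypropyl)-7-methoxy-1-benzofuran-2-yl]-7-methoxy-2,3-dihydro-1-benzofuran-2-yl]-2-methoxyphenol | COc1cc([C@H]2Oc3c(OC)cc(-c4cc5cc(CCCO)cc(OC)c5o4)cc3[C@@H]2CO)ccc1O | target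

**Step count**

Total: 14 steps. Longest linear sequence: 11 steps (steps 1–4, 6–10, 13, 14).

**Steps most likely to fail**

Step 13. The [3,3] shift may be diverted to the methoxy-bearing ortho carbon, the N–O bond may break without C–C bond formation, or the acid may open the dihydrobenzofuran at C2. The fallback builds the benzofuran by alkyne coupling and cycloisomerisation, setting out from bromide 16 and phenol 20 and returning at 24. Sonogashira coupling of 16 with trimethylsilylacetylene (PdCl2(PPh3)2, CuI, Et3N, DMF, 70 °C) should give [(2S,3R)-2-(4-acetoxy-3-methoxyphenyl)-7-methoxy-5-[(trimethylsilyl)ethynyl]-2,3-dihydro-1-benzofuran-3-yl]methyl acetate F1. Buffered desilylation (Bu4NF, AcOH, THF, 0 °C) should give [(2S,3R)-2-(4-acetoxy-3-methoxyphenyl)-5-ethynyl-7-methoxy-2,3-dihydro-1-benzofuran-3-yl]methyl acetate F2. Iodination of 20 ortho to the hydroxyl (NIS, cat TsOH, MeCN) should give 3-(4-hydroxy-3-iodo-5-methoxyphenyl)propyl acetate F3. Sonogashira coupling of F2 with F3 with in situ 5-endo-dig cyclisation of the o-alkynylphenol (PdCl2(PPh3)2, CuI, Et3N, DMF, 60 °C) should then deliver 24.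

Step 12. Ring amination or oxidation of the electron-rich phenoxide may compete with O-amination, and the aminating agent or the O-aryl hydroxylamine may decompose before isolation. The fallback makes the O–N bond by copper-mediated coupling, setting out from 20 and returning at 22. Triflation (Tf2O, pyridine, CH2Cl2, 0 °C) should give 3-[3-methoxy-4-(trifluoromethylsulfonyloxy)phenyl]propyl acetate F4. Miyaura borylation (B2pin2, PdCl2(dppf), KOAc, dioxane, 80 °C) should give 3-[3-methoxy-4-(4,4,5,5-tetramethyl-1,3,2-dioxaborolan-2-yl)phenyl]propyl acetate F5, and periodate cleavage of the pinacol ester (NaIO4, NH4OAc, acetone/water) should give [4-(3-acetoxypropyl)-2-methoxyphenyl]boronic acid F6. Chan–Lam coupling with N-hydroxyphthalimide (Cu(OAc)2, pyridine, 4 Å molecular sieves, 1,2-dichloroethane, air, rt) should give 3-{3-methoxy-4-[(1,3-dioxoisoindolin-2-yl)oxy]phenyl}propyl acetate F7. Brief hydrazinolysis (N2H4·H2O, CH2Cl2/MeOH, 0 °C) should then release 22.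

Step 7. Hydride may attack the ring carbonyl of the hindered α-aryl imide and open the oxazolidinone, or the basic medium may trigger retro-aldol cleavage. The fallback separates auxiliary removal from reduction, setting out from 12 and returning at 13. Hydroperoxide hydrolysis (LiOH, H2O2, THF/water, 0 °C), which is selective for the exocyclic carbonyl, should give (2S,3S)-2-[5-bromo-3-methoxy-2-(methoxymethoxy)phenyl]-3-hydroxy-3-[3-methoxy-4-(methoxymethoxy)phenyl]propanoic acid F8. Borane reduction of the acid (BH3·SMe2, THF, 0 °C to rt) should then give diol 13.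

**Further compounds**

F1 | step 13 | [(2S,3R)-2-(4-acetoxy-3-methoxyphenyl)-7-methoxy-5-[(trimethylsilyl)ethynyl]-2,3-dihydro-1-benzofuran-3-yl]methyl acetate | COc1cc([C@H]2Oc3c(OC)cc(C#C[Si](C)(C)C)cc3[C@@H]2COC(C)=O)ccc1OC(C)=O
F2 | step 13 | [(2S,3R)-2-(4-acetoxy-3-methoxyphenyl)-5-ethynyl-7-methoxy-2,3-dihydro-1-benzofuran-3-yl]methyl acetate | COc1cc([C@H]2Oc3c(OC)cc(C#C)cc3[C@@H]2COC(C)=O)ccc1OC(C)=O
F3 | step 13 | 3-(4-hydroxy-3-iodo-5-methoxyphenyl)propyl acetate | CC(=O)OCCCc1cc(I)c(O)c(OC)c1
F4 | step 12 | 3-[3-methoxy-4-(trifluoromethylsulfonyloxy)phenyl]propyl acetate | CC(=O)OCCCc1ccc(OS(=O)(=O)C(F)(F)F)c(OC)c1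
F5 | step 12 | 3-[3-methoxy-4-(4,4,5,5-tetramethyl-1,3,2-dioxaborolan-2-yl)phenyl]propyl acetate | CC(=O)OCCCc1ccc(B2OC(C)(C)C(C)(C)O2)c(OC)c1
F6 | step 12 | [4-(3-acetoxypropyl)-2-methoxyphenyl]boronic acid | CC(=O)OCCCc1ccc(B(O)O)c(OC)c1
F7 | step 12 | 3-{3-methoxy-4-[(1,3-dioxoisoindolin-2-yl)oxy]phenyl}propyl acetate | CC(=O)OCCCc1ccc(ON2C(=O)c3ccccc3C2=O)c(OC)c1
F8 | step 7 | (2S,3S)-2-[5-bromo-3-methoxy-2-(methoxymethoxy)phenyl]-3-hydroxy-3-[3-methoxy-4-(methoxymethoxy)phenyl]propanoic acid | COCOc1ccc([C@@H](O)[C@@H](C(=O)O)c2cc(Br)cc(OC)c2OCOC)cc1OC
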